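## Retrosynthetic overview

1. Target ⇐ global O-debenzylation of its octabenzyl ether ⇐ acid-induced closure of the 2,4-bis(benzyloxy)styryl unit onto ring B. The seven-membered ring is formed last and sets the diarylmethine centre.
2. Key C–C bonds (C2–C3 of both dihydrobenzofurans, made during the fragment union): a bis(o-quinone methide) is attacked twice by a chiral sulfonium benzylide. The ylide carbon is a carbanionic, polarity-reversed form of the p-alkoxybenzyl cation, so two normally electrophilic carbons are joined each time and both trans-dihydrobenzofurans close in the same flask.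
3. The bis(o-quinone methide) is assembled in that flask from three pieces by two aryllithium additions to O-Boc salicylaldehydes. Lithium keeps each adduct as a phenoxide carbonate until MgBr2 unmasks both.
4. Building blocks: ring-B O-Boc aldehyde from 4-bromo-2,6-difluorobenzaldehyde; ring-C O-Boc stilbene aldehyde from 1,3-bis(benzyloxy)-5-bromobenzene (Vilsmeier–Haack, Heck); sulfonium salt from isothiocineole.
5. Ring order: the two dihydrofurans (on rings B and C) together → seven-membered carbocycle.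

Assumption: the benzylide from (1R,4R,5R)-isothiocineole is taken to deliver the (2S,3S) dihydrobenzofuran; if the sense proves opposite, the mirror-image sulfide from (S)-limonene is used in steps 4 and 10 with no other change.

## Route

Step 1
Reactants: 1 4-bromo-2,6-difluorobenzaldehyde
Product: 2 2,6-bis(benzyloxy)-4-bromobenzaldehyde
Conditions: BnOH (2.4 equiv), KOtBu (2.3 equiv), THF, 0 → 50 °C
Reagents that add atoms: benzyl alcohol OCc1ccccc1
Why: Double SNAr: both fluorides are ortho to the formyl group and far better nucleofuges than the para bromide, which is kept.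

Step 2
Reactants: 2 2,6-bis(benzyloxy)-4-bromobenzaldehyde
Product: 3 2-(benzyloxy)-4-bromo-6-hydroxybenzaldehyde
Conditions: MgBr2·OEt2 (1.1 equiv), toluene/Et2O, 60 °C; then H2O
Reagents that add atoms: none
Why: Chelation-controlled cleavage of a benzyl ether ortho to a carbonyl; the magnesium phenoxide chelate formed after the first cleavage protects the second ether.

Step 3
Reactants: 3 2-(benzyloxy)-4-bromo-6-hydroxybenzaldehyde
Product: 4 3-(benzyloxy)-5-bromo-2-formylphenyl tert-butyl carbonate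
Conditions: Boc2O, iPr2NEt, DMAP (cat.), CH2Cl2, 0 °C → rt
Reagents that add atoms: di-tert-butyl dicarbonate CC(C)(C)OC(=O)OC(=O)OC(C)(C)C
Why: DMAP-catalysed O-acylation of the phenol installs the carbonate that later migrates and leaves to unmask the o-quinone methide.

Step 4
Reactants: 5 4-(benzyloxy)benzyl bromide; 6 (1R,4R,5R)-isothiocineole
Product: 7 (1R,4R,5R)-6-[4-(benzyloxy)benzyl]-4,7,7-trimethyl-6-thiabicyclo[3.2.1]octan-6-ium trifluoromethanesulfonate
Conditions: LiOSO2CF3 (5 equiv), CH2Cl2/H2O, rt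
Reagents that add atoms: lithium trifluoromethanesulfonate [Li+].[O-]S(=O)(=O)C(F)(F)F
Why: S-alkylation of the sulfide by the reactive p-alkoxybenzyl bromide with anion exchange gives a crystalline sulfonium salt, alkylated on the less hindered (exo) sulfur lone pair as a single sulfur epimer.

Step 5
Reactants: 8 1,3-bis(benzyloxy)-5-bromobenzene
Product: 9 2,4-bis(benzyloxy)-6-bromobenzaldehyde
Conditions: POCl3, DMF, 80 °C; then H2O
Reagents that add atoms: N,N-dimethylformamide CN(C)C=O; water O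
Why: Vilsmeier–Haack formylation goes para to one benzyloxy group and ortho to the other (next to Br), not at the more hindered position between the two ethers.

Step 6
Reactants: 10 2,4-bis(benzyloxy)benzaldehyde
Product: 11 2,4-bis(benzyloxy)-1-ethenylbenzene
Conditions: Ph3PCH3Br, KOtBu, THF, 0 °C → rt
Reagents that add atoms: methyltriphenylphosphonium bromide C[P+](c1ccccc1)(c1ccccc1)c1ccccc1.[Br-]
Why: Wittig methylenation of an aryl aldehyde; the styrene is used directly.

Step 7
Reactants: 9 2,4-bis(benzyloxy)-6-bromobenzaldehyde; 11 2,4-bis(benzyloxy)-1-ethenylbenzene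
Product: 12 2,4-bis(benzyloxy)-6-[(E)-2-[2,4-bis(benzyloxy)phenyl]ethenyl]benzaldehyde
Conditions: Pd(OAc)2 (5 mol %), P(o-tol)3 (10 mol %), Et3N, DMF, 100 °C
Reagents that add atoms: none
Why: Mizoroki–Heck coupling of an aryl bromide activated by the ortho formyl group with a terminal styrene gives the (E)-stilbene by β-arylation and syn β-hydride elimination.

Step 8
Reactants: 12 2,4-bis(benzyloxy)-6-[(E)-2-[2,4-bis(benzyloxy)phenyl]ethenyl]benzaldehyde
Product: 13 4-(benzyloxy)-2-[(E)-2-[2,4-bis(benzyloxy)phenyl]ethenyl]-6-hydroxybenzaldehyde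
Conditions: MgBr2·OEt2 (1.2 equiv), toluene/Et2O, 60 °C; then H2O
Reagents that add atoms: none
Why: Chelation-controlled debenzylation: only the ether ortho to the formyl group can chelate magnesium, so the three other benzyl ethers and the stilbene are untouched.

Step 9
Reactants: 13 4-(benzyloxy)-2-[(E)-2-[2,4-bis(benzyloxy)phenyl]ethenyl]-6-hydroxybenzaldehyde
Product: 14 5-(benzyloxy)-3-[(E)-2-[2,4-bis(benzyloxy)phenyl]ethenyl]-2-formylphenyl tert-butyl carbonate
Conditions: Boc2O, iPr2NEt, DMAP (cat.), CH2Cl2, 0 °C → rt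
Reagents that add atoms: di-tert-butyl dicarbonate CC(C)(C)OC(=O)OC(=O)OC(C)(C)C
Why: DMAP-catalysed O-acylation of the phenol, as in step 3.

Step 10
Reactants: 8 1,3-bis(benzyloxy)-5-bromobenzene; 4 3-(benzyloxy)-5-bromo-2-formylphenyl tert-butyl carbonate; 14 5-(benzyloxy)-3-[(E)-2-[2,4-bis(benzyloxy)phenyl]ethenyl]-2-formylphenyl tert-butyl carbonate; 7 sulfonium triflate (2.6 equiv)
Product: 21 (2S,3S)-6-(benzyloxy)-2-[4-(benzyloxy)phenyl]-3-[(2S,3S)-4-(benzyloxy)-2-[4-(benzyloxy)phenyl]-3-[3,5-bis(benzyloxy)phenyl]-2,3-dihydro-1-benzofuran-6-yl]-4-[(E)-2-[2,4-bis(benzyloxy)phenyl]ethenyl]-2,3-dihydro-1-benzofuran, via aryllithium 15 (not isolated), via lithium phenoxide carbonate 16 (not isolated), via aryllithium 17 (not isolated), via dilithium bis-carbonate 18 (not isolated), via sulfonium ylide 19 (not isolated), via bis-o-quinone methide 20 (not isolated)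
Conditions: 8, t-BuLi (2.0 equiv), THF, −78 °C; 4, −78 °C; t-BuLi (2.0 equiv), −95 °C; 14, −95 → −78 °C; MgBr2·OEt2 (3 equiv), −78 → −30 °C; recool to −78 °C, ylide from 7 (2.6 equiv) and LiN(SiMe3)2 (THF, −78 °C); −78 → 0 °C
Reagents that add atoms: none
Why: Proposed new method: aryllithium 15 adds to the O-Boc aldehyde 4 and the new alkoxide takes over the Boc group, but with lithium as the only counter-ion the phenoxide–benzylic carbonate 16 does not eliminate at −78 °C (the known lithium/magnesium switch of anionic o-quinone-methide generation), so its aryl bromide can be exchanged with t-BuLi at −95 °C (Parham-type low-temperature exchange, faster than attack on the hindered tert-butyl carbonate) and aryllithium 17 stores a second such unit by addition to 14; MgBr2 then triggers β-elimination of both carbonates of 18, and each electrophilic methide carbon of 20 is attacked by the carbanionic carbon of ylide 19, a polarity-reversed equivalent of the p-alkoxybenzyl cation, before the phenoxide displaces the sulfide (Michael addition/SN2, a double sulfur-ylide [4+1] annulation; closest known types are sulfonium-ylide [4+1] annulations of o-quinone methides and isothiocineole-based asymmetric epoxidation); the rigid bicyclic sulfide fixes the ylide face and so each C2, anti addition to the favoured methide geometry sets each C3, both rings come out trans-(2S,3S) under reagent control, and because two independent reagent-controlled events are needed the minor sense ends up mainly in a separable diastereomer, which raises the enantiomeric purity of 21.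

Step 11
Reactants: 21 protected linear bis-dihydrobenzofuran stilbene
Product: 22 octa-O-benzyl ether of 23 (all eight phenols as benzyl ethers; five stereocentres all S)
Conditions: CF3CO2H (10 equiv), CH2Cl2 (5 mM), −20 → 0 °C
Reagents that add atoms: none
Why: Intramolecular Friedel–Crafts hydroarylation (the ring closure known for ε-viniferin → ampelopsin B): protonation at the ring-C-bound alkene carbon gives a 2,4-dialkoxybenzyl cation that is attacked 7-endo by C7 of the ring-B benzofuran (ortho to the ring oxygen, para to OBn; C5 is shielded by the 4-benzyloxy group), and the aryl group takes the pseudo-axial position on the face of H-3 of the ring-C dihydrofuran, away from the flanking furan oxygen, which gives the S methine under substrate control.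

Step 12
Reactants: 22 octa-O-benzyl ether of 23
Product: 23 CNP0154774.1 (target)
Conditions: BCl3 (24 equiv), C6HMe5 (30 equiv), CH2Cl2, −78 °C; then MeOH/H2O
Reagents that add atoms: none
Why: Lewis-acid debenzylation with a non-basic cation scavenger removes all eight benzyl ethers at −78 °C without ionising the benzylic C–O bonds of the dihydrobenzofurans (which hydrogenolysis would cleave); no stereocentre is touched.

## Compound list

1 | 4-bromo-2,6-difluorobenzaldehyde | O=Cc1c(F)cc(Br)cc1F | starting material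
2 | 2,6-bis(benzyloxy)-4-bromobenzaldehyde | O=Cc1c(OCc2ccccc2)cc(Br)cc1OCc1ccccc1 | intermediate
3 | 2-(benzyloxy)-4-bromo-6-hydroxybenzaldehyde | O=Cc1c(O)cc(Br)cc1OCc1ccccc1 | intermediate
4 | 3-(benzyloxy)-5-bromo-2-formylphenyl tert-butyl carbonate | O=Cc1c(OC(=O)OC(C)(C)C)cc(Br)cc1OCc1ccccc1 | intermediate
5 | 4-(benzyloxy)benzyl bromide | BrCc1ccc(OCc2ccccc2)cc1 | starting material
6 | (1R,4R,5R)-4,7,7-trimethyl-6-thiabicyclo[3.2.1]octane (isothiocineole) | C[C@@H]1CC[C@@H]2C[C@H]1SC2(C)C | starting material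
7 | (1R,4R,5R)-6-[4-(benzyloxy)benzyl]-4,7,7-trimethyl-6-thiabicyclo[3.2.1]octan-6-ium trifluoromethanesulfonate (benzyl on the exo lone pair of sulfur, single sulfur epimer; sulfur left unassigned in the SMILES) | C[C@@H]1CC[C@@H]2C[C@H]1[S+](Cc1ccc(OCc3ccccc3)cc1)C2(C)C.[O-]S(=O)(=O)C(F)(F)F | intermediate
8 | 1,3-bis(benzyloxy)-5-bromobenzene | Brc1cc(OCc2ccccc2)cc(OCc2ccccc2)c1 | starting material
9 | 2,4-bis(benzyloxy)-6-bromobenzaldehyde | O=Cc1c(Br)cc(OCc2ccccc2)cc1OCc1ccccc1 | intermediate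
10 | 2,4-bis(benzyloxy)benzaldehyde | O=Cc1ccc(OCc2ccccc2)cc1OCc1ccccc1 | starting material
11 | 2,4-bis(benzyloxy)-1-ethenylbenzene | C=Cc1ccc(OCc2ccccc2)cc1OCc1ccccc1 | intermediate
12 | 2,4-bis(benzyloxy)-6-[(E)-2-[2,4-bis(benzyloxy)phenyl]ethenyl]benzaldehyde | O=Cc1c(/C=C/c2ccc(OCc3ccccc3)cc2OCc2ccccc2)cc(OCc2ccccc2)cc1OCc1ccccc1 | intermediate
13 | 4-(benzyloxy)-2-[(E)-2-[2,4-bis(benzyloxy)phenyl]ethenyl]-6-hydroxybenzaldehyde | O=Cc1c(/C=C/c2ccc(OCc3ccccc3)cc2OCc2ccccc2)cc(OCc2ccccc2)cc1O | intermediate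
14 | 5-(benzyloxy)-3-[(E)-2-[2,4-bis(benzyloxy)phenyl]ethenyl]-2-formylphenyl tert-butyl carbonate | O=Cc1c(/C=C/c2ccc(OCc3ccccc3)cc2OCc2ccccc2)cc(OCc2ccccc2)cc1OC(=O)OC(C)(C)C | intermediate
15 | [3,5-bis(benzyloxy)phenyl]lithium | [Li]c1cc(OCc2ccccc2)cc(OCc2ccccc2)c1 | intermediate
16 | lithium 3-(benzyloxy)-2-{[3,5-bis(benzyloxy)phenyl][(tert-butoxycarbonyl)oxy]methyl}-5-bromophenolate (carbinol carbon racemic) | [Li]Oc1cc(Br)cc(OCc2ccccc2)c1C(OC(=O)OC(C)(C)C)c1cc(OCc2ccccc2)cc(OCc2ccccc2)c1 | intermediate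
17 | lithium 3-(benzyloxy)-2-{[3,5-bis(benzyloxy)phenyl][(tert-butoxycarbonyl)oxy]methyl}-5-lithiophenolate (carbinol carbon racemic) | [Li]Oc1cc([Li])cc(OCc2ccccc2)c1C(OC(=O)OC(C)(C)C)c1cc(OCc2ccccc2)cc(OCc2ccccc2)c1 | intermediate
18 | dilithium salt of 3-(benzyloxy)-2-{[3,5-bis(benzyloxy)phenyl][(tert-butoxycarbonyl)oxy]methyl}-5-{[4-(benzyloxy)-2-[(E)-2-[2,4-bis(benzyloxy)phenyl]ethenyl]-6-hydroxyphenyl][(tert-butoxycarbonyl)oxy]methyl}phenol (both carbinol carbons unassigned) | [Li]Oc1cc(cc(OCc2ccccc2)c1C(OC(=O)OC(C)(C)C)c1cc(OCc2ccccc2)cc(OCc2ccccc2)c1)C(OC(=O)OC(C)(C)C)c1c(O[Li])cc(OCc2ccccc2)cc1/C=C/c1ccc(OCc2ccccc2)cc1OCc1ccccc1 | intermediate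
19 | sulfonium ylide of 7: (1R,4R,5R)-6-[4-(benzyloxy)benzylidene]-4,7,7-trimethyl-6λ4-thiabicyclo[3.2.1]octane | C[C@@H]1CC[C@@H]2C[C@H]1[S+]([CH-]c1ccc(OCc3ccccc3)cc1)C2(C)C | intermediate
20 | bis(o-quinone methide): 5-(benzyloxy)-6-[3,5-bis(benzyloxy)benzylidene]-3-({4-(benzyloxy)-2-[(E)-2-[2,4-bis(benzyloxy)phenyl]ethenyl]-6-oxocyclohexa-2,4-dien-1-ylidene}methyl)cyclohexa-2,4-dien-1-one (exocyclic alkene geometries not assigned) | O=C1C=C(C=C2C(=O)C=C(OCc3ccccc3)C=C2/C=C/c2ccc(OCc3ccccc3)cc2OCc2ccccc2)C=C(OCc2ccccc2)C1=Cc1cc(OCc2ccccc2)cc(OCc2ccccc2)c1 | intermediate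
21 | (2S,3S)-6-(benzyloxy)-2-[4-(benzyloxy)phenyl]-3-[(2S,3S)-4-(benzyloxy)-2-[4-(benzyloxy)phenyl]-3-[3,5-bis(benzyloxy)phenyl]-2,3-dihydro-1-benzofuran-6-yl]-4-[(E)-2-[2,4-bis(benzyloxy)phenyl]ethenyl]-2,3-dihydro-1-benzofuran | c1ccccc1COc1ccc(cc1)[C@H]2Oc3cc(cc(OCc4ccccc4)c3[C@@H]2c4cc(OCc5ccccc5)cc(OCc5ccccc5)c4)[C@H]5c6c(cc(OCc7ccccc7)cc6O[C@@H]5c7ccc(OCc8ccccc8)cc7)/C=C/c8ccc(OCc9ccccc9)cc8OCc9ccccc9 | intermediate
22 | octa-O-benzyl ether of 23: both trans-(2S,3S)-dihydrobenzofurans, seven-membered ring closed between C7 of the ring-B benzofuran and the (S)-configured methine bearing the 2,4-bis(benzyloxy)phenyl group | c1ccccc1COc1ccc(cc1)[C@H]2Oc3c4c(cc(OCc5ccccc5)c3[C@@H]2c5cc(OCc6ccccc6)cc(OCc6ccccc6)c5)[C@H]6c7c(cc(OCc8ccccc8)cc7O[C@@H]6c8ccc(OCc9ccccc9)cc8)C[C@H]4c9ccc(OCc1ccccc1)cc9OCc1ccccc1 | intermediate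
23 | CNP0154774.1: two trans-(2S,3S)-2-(4-hydroxyphenyl)-2,3-dihydrobenzofurans (ring B carrying the 3,5-dihydroxyphenyl group, ring C peri-fused to the carbocycle) joined through a seven-membered ring whose CH2–CH methine bears 2,4-dihydroxyphenyl; five stereocentres all S | Oc1ccc([C@H]2Oc3c4c(cc(O)c3[C@@H]2c2cc(O)cc(O)c2)[C@H]2c3c(cc(O)cc3O[C@@H]2c2ccc(O)cc2)C[C@H]4c2ccc(O)cc2O)cc1 | target

## Step count and risks

Total steps: 12. Longest linear sequence: 7 (steps 5, 7, 8, 9, 10, 11, 12; the line through steps 6, 7, 8, 9, 10, 11, 12 is equally long; the ring-B line 1, 2, 3, 10, 11, 12 has six).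

**First risk: step 10.** Everything is asked of one flask. The second bromine–lithium exchange must outrun attack on the carbonate of 16, lithium must hold both carbonates until MgBr2 is added, and 20 must last until the ylide arrives. The level of induction at each C3 also depends on the methide geometry. The fallback sets out from 4 (with 8, 7 and 14) and comes back at 21; it splits the union into two separately run annulations with an isolated intermediate.
- Make [3,5-bis(benzyloxy)phenyl]magnesium bromide F1 from 8 (Mg, THF) and add it to 4 at −78 °C.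
- On warming to −20 °C the adduct gives the o-quinone methide 5-(benzyloxy)-6-[3,5-bis(benzyloxy)benzylidene]-3-bromocyclohexa-2,4-dien-1-one F2.
- A portion of ylide 19 converts it into (2S,3S)-4-(benzyloxy)-2-[4-(benzyloxy)phenyl]-3-[3,5-bis(benzyloxy)phenyl]-6-bromo-2,3-dihydro-1-benzofuran F3, which is isolated and purified.
- n-BuLi (THF, −78 °C) then gives [(2S,3S)-4-(benzyloxy)-2-[4-(benzyloxy)phenyl]-3-[3,5-bis(benzyloxy)phenyl]-2,3-dihydro-1-benzofuran-6-yl]lithium F4.
- MgBr2·OEt2 turns it into [(2S,3S)-4-(benzyloxy)-2-[4-(benzyloxy)phenyl]-3-[3,5-bis(benzyloxy)phenyl]-2,3-dihydro-1-benzofuran-6-yl]magnesium bromide F5.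
- Addition to 14 and warming gives the o-quinone methide 3-(benzyloxy)-5-[(E)-2-[2,4-bis(benzyloxy)phenyl]ethenyl]-6-{[(2S,3S)-4-(benzyloxy)-2-[4-(benzyloxy)phenyl]-3-[3,5-bis(benzyloxy)phenyl]-2,3-dihydro-1-benzofuran-6-yl]methylidene}cyclohexa-2,4-dien-1-one F6, which a second, freshly made portion of ylide 19 closes to 21.

**Second risk: step 11.** Ring closure could occur at C5 instead of C7 of ring B, or give the epimeric methine, on the fully benzylated substrate. The fallback sets out from 21 and comes back at 23 by reversing the order. Debenzylate first (BCl3, C6HMe5, CH2Cl2, −78 °C) to the free linear trimer (2S,3S)-3-[(2S,3S)-3-(3,5-dihydroxyphenyl)-4-hydroxy-2-(4-hydroxyphenyl)-2,3-dihydro-1-benzofuran-6-yl]-4-[(E)-2-(2,4-dihydroxyphenyl)ethenyl]-2-(4-hydroxyphenyl)-2,3-dihydro-1-benzofuran-6-ol F7. Then close the seven-membered ring on the octaphenol under reversible protic conditions (HCl, MeOH, 40 °C), as in the ε-viniferin → ampelopsin B conversion, so that the thermodynamic methine epimer is reached. Regiochemistry on ring B is then no longer steered by the benzyl ether and must be checked.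

**Third risk: step 8.** MgBr2 releases benzyl bromide and traces of HBr next to an electron-rich stilbene, which may be benzylated or isomerised, and the debenzylation may stall. The fallback sets out from 9 and comes back at 13 by moving the debenzylation ahead of the alkene. Treat 9 with MgBr2·OEt2 (toluene/Et2O, 60 °C) to give 4-(benzyloxy)-2-bromo-6-hydroxybenzaldehyde F8. Then couple F8 with 11 under Mizoroki–Heck conditions (Pd(OAc)2, P(o-tol)3, Et3N, DMF, 100 °C), which gives 13 directly.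

Further compounds

F1 | step 10 | [3,5-bis(benzyloxy)phenyl]magnesium bromide | Br[Mg]c1cc(OCc2ccccc2)cc(OCc2ccccc2)c1
F2 | step 10 | 5-(benzyloxy)-6-[3,5-bis(benzyloxy)benzylidene]-3-bromocyclohexa-2,4-dien-1-one (exocyclic alkene geometry not assigned) | O=C1C=C(Br)C=C(OCc2ccccc2)C1=Cc1cc(OCc2ccccc2)cc(OCc2ccccc2)c1
F3 | step 10 | (2S,3S)-4-(benzyloxy)-2-[4-(benzyloxy)phenyl]-3-[3,5-bis(benzyloxy)phenyl]-6-bromo-2,3-dihydro-1-benzofuran | c1ccccc1COc1ccc(cc1)[C@H]2Oc3cc(Br)cc(OCc4ccccc4)c3[C@@H]2c4cc(OCc5ccccc5)cc(OCc5ccccc5)c4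
F4 | step 10 | [(2S,3S)-4-(benzyloxy)-2-[4-(benzyloxy)phenyl]-3-[3,5-bis(benzyloxy)phenyl]-2,3-dihydro-1-benzofuran-6-yl]lithium | c1ccccc1COc1ccc(cc1)[C@H]2Oc3cc([Li])cc(OCc4ccccc4)c3[C@@H]2c4cc(OCc5ccccc5)cc(OCc5ccccc5)c4
F5 | step 10 | [(2S,3S)-4-(benzyloxy)-2-[4-(benzyloxy)phenyl]-3-[3,5-bis(benzyloxy)phenyl]-2,3-dihydro-1-benzofuran-6-yl]magnesium bromide | c1ccccc1COc1ccc(cc1)[C@H]2Oc3cc([Mg]Br)cc(OCc4ccccc4)c3[C@@H]2c4cc(OCc5ccccc5)cc(OCc5ccccc5)c4
F6 | step 10 | 3-(benzyloxy)-5-[(E)-2-[2,4-bis(benzyloxy)phenyl]ethenyl]-6-{[(2S,3S)-4-(benzyloxy)-2-[4-(benzyloxy)phenyl]-3-[3,5-bis(benzyloxy)phenyl]-2,3-dihydro-1-benzofuran-6-yl]methylidene}cyclohexa-2,4-dien-1-one (exocyclic alkene geometry not assigned) | c1ccccc1COc1ccc(cc1)[C@H]2Oc3cc(cc(OCc4ccccc4)c3[C@@H]2c4cc(OCc5ccccc5)cc(OCc5ccccc5)c4)C=C5C(=O)C=C(OCc6ccccc6)C=C5/C=C/c6ccc(OCc7ccccc7)cc6OCc7ccccc7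
F7 | step 11 | (2S,3S)-3-[(2S,3S)-3-(3,5-dihydroxyphenyl)-4-hydroxy-2-(4-hydroxyphenyl)-2,3-dihydro-1-benzofuran-6-yl]-4-[(E)-2-(2,4-dihydroxyphenyl)ethenyl]-2-(4-hydroxyphenyl)-2,3-dihydro-1-benzofuran-6-ol | Oc1ccc(cc1)[C@H]2Oc3cc(cc(O)c3[C@@H]2c4cc(O)cc(O)c4)[C@H]5c6c(cc(O)cc6O[C@@H]5c7ccc(O)cc7)/C=C/c8ccc(O)cc8O
F8 | step 8 | 4-(benzyloxy)-2-bromo-6-hydroxybenzaldehyde | O=Cc1c(O)cc(OCc2ccccc2)cc1Br
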